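The cyclopentene ring is divided into a two-carbon unit (quaternary carbinol C-5 and acetoxy carbon C-1) and a three-carbon unit (C-2=C-3–C-4). One operation makes C-1–C-2 and C-4–C-5: the magnesium enolate of a 2-silyloxy-3-oxo aldehyde (C-5 nucleophilic, C-1 formyl) adds to the carbonyl of cyclopropenone, the strained ring opens to a cis-β-acylvinyl anion, and this closes on the aldehyde. The step exploits the 1,3-dicarbonyl relation between the tridecanoyl carbonyl and C-1 through C-5, and the cis alkene C-2=C-3 next to oxygenated C-4, which together are cyclopropenone. Lipase resolution and reduction of the C-4 ketone complete the route.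

Key step: step 6

Remark: compounds made as racemates (4, 10–14, F2–F4) are named rac- or "racemic" and drawn as one enantiomer; ring atoms are numbered as in cyclopent-2-en-1-yl acetate (C-1 OAc, C-4 OH, C-5 quaternary); cyclopropenone 8 is assumed not to be purchasable and is made in steps 3–5.

Step 1
Reactants: 1 (tert-butyldimethylsilyloxy)acetaldehyde
Product: 2 (Z)-1,2-bis[(tert-butyldimethylsilyl)oxy]ethene
Conditions: TBSOTf, Et3N, CH2Cl2, 0 °C → rt
Reagents that add atoms: tert-butyldimethylsilyl trifluoromethanesulfonate, CC(C)(C)[Si](C)(C)OS(=O)(=O)C(F)(F)F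
Why: O-silylation of the aldehyde enol (silyl enol ether formation) should give the symmetrical bis-silyl enediol ether; its Z/E ratio does not matter because the two alkene carbons are equivalent and the double bond is consumed in step 2.

Step 2
Reactants: 2 (Z)-1,2-bis[(tert-butyldimethylsilyl)oxy]ethene; 3 tridecanoyl chloride
Product: 4 2-[(tert-butyldimethylsilyl)oxy]-3-oxopentadecanal
Conditions: ZnCl2 (20 mol %), CH2Cl2, 0 °C → rt; pH 7 buffer
Reagents that add atoms: none
Why: ZnCl2-promoted C-acylation of a silyl enol ether by an acid chloride (Mukaiyama-type), with loss of the silyl group from the oxocarbenium oxygen, should give the α-silyloxy β-keto aldehyde (mainly as its chelated enol) without a regiochemical question, since both alkene carbons of 2 are identical; its one stereocentre is labile and is erased in step 6.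

Step 3
Reactants: 5 2,3-dichloroprop-1-ene
Product: 6 1-bromo-3-chloro-2,2-dimethoxypropane
Conditions: NBS, MeOH, H2SO4 (cat.), rt
Reagents that add atoms: N-bromosuccinimide, O=C1CCC(=O)N1Br; methanol, CO
Why: Bromo-methoxylation of the vinyl chloride followed by methanolysis of the α-chloro ether should give the dimethyl ketal of 1-bromo-3-chloroacetone.

Step 4
Reactants: 6 1-bromo-3-chloro-2,2-dimethoxypropane
Product: 7 3,3-dimethoxycycloprop-1-ene
Conditions: KNH2, NH3 (l), −50 °C; NH4Cl
Reagents that add atoms: none
Why: Amide-induced double dehydrohalogenation (1,3- then 1,2-elimination) should close and desaturate the three-membered ring while the ketal masks the carbonyl.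

Step 5
Reactants: 7 3,3-dimethoxycycloprop-1-ene
Product: 8 cyclopropenone
Conditions: H2O, H2SO4 (cat.), CH2Cl2, 0 °C; dried cold and used at once as a CH2Cl2 solution
Reagents that add atoms: water, O
Why: Acid-catalysed ketal hydrolysis should free the ketone, whose cyclopropenium-oxide character makes it handleable as a cold solution.

Step 6
Reactants: 4 2-[(tert-butyldimethylsilyl)oxy]-3-oxopentadecanal; 8 cyclopropenone
Product: 13 rac-(1S,5S)-5-[(tert-butyldimethylsilyl)oxy]-4-oxo-5-tridecanoylcyclopent-2-en-1-yl acetate, via chloromagnesium enolate 9 (not isolated), via magnesium cyclopropenolate 10 (not isolated), via (Z)-vinylmagnesium ketoaldehyde 11 (not isolated), via magnesium aldolate 12 (not isolated)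
Conditions: t-BuMgCl (1.05 equiv), THF, −40 °C; 8 (1.5 equiv, CH2Cl2 solution), −78 → 0 °C; Ac2O, DMAP (cat.), 0 °C
Reagents that add atoms: acetic anhydride, CC(=O)OC(C)=O
Why: Proposed new method: the chelated enolate 9 should add through carbon to the carbonyl carbon of 8 (closed aldol-type transition state), the strained cyclopropenolate 10 should fragment to the (Z)-β-acylvinylmagnesium species 11, and 11 should add to the neighbouring formyl group (5-exo-trig closure of the cyclopentenone) to give aldolate 12, which Ac2O traps before it can revert by retro-aldol opening. The closest known reaction types are the opening of cyclopropenones by hydroxide, alkoxides and amines to cis-acrylic acid derivatives and the formal insertion of enamine C=C bonds into diarylcyclopropenones to give cyclopent-2-enones; magnesium-mediated C-acylation of 1,3-dicarbonyl compounds is the model for C- over O-attack. The cis ring alkene is inherited from the three-membered ring, since the carbon–magnesium bond replaces the broken ring bond. The quaternary centre forms without control (racemate); the carbinol centre is set relative to it by the formyl rotamer that keeps C=O anti to the bulky, non-chelating OTBS group and bridged by magnesium to the acyl carbonyl, so the new oxygen should end cis to the acyl group and trans to OTBS. The step needs 1,2-addition to 8 (a conjugate adduct can only revert, whereas 10 fragments irreversibly) and closure of 11 on the aldehyde and not the ketone (the aldehyde is the better electrophile, both closures being five-membered). The fully substituted enolate carbon of 4 leaves no acidic C–H that could quench 11.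

Step 7
Reactants: 13 rac-(1S,5S)-5-[(tert-butyldimethylsilyl)oxy]-4-oxo-5-tridecanoylcyclopent-2-en-1-yl acetate
Product: 14 rac-(1S,5S)-5-hydroxy-4-oxo-5-tridecanoylcyclopent-2-en-1-yl acetate
Conditions: HF·pyridine, THF, 0 °C → rt
Reagents that add atoms: none
Why: Fluoride-driven Si–O cleavage under acidic conditions should free the tertiary alcohol without acetyl migration (the acetate is trans to it on the ring) and without base-induced cleavage of the α-hydroxy β-diketone.

Step 8
Reactants: 14 rac-(1S,5S)-5-hydroxy-4-oxo-5-tridecanoylcyclopent-2-en-1-yl acetate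
Product: 15 (1S,5S)-5-hydroxy-4-oxo-5-tridecanoylcyclopent-2-en-1-yl acetate
Conditions: immobilised Candida antarctica lipase B, n-BuOH, t-BuOMe, 30 °C, stopped just beyond half conversion
Reagents that add atoms: none
Why: Lipase-catalysed kinetic resolution by enantioselective alcoholysis: by the empirical size rule for lipases the acetate whose carbinol carbon is (R) (large group the quaternary carbon, medium group the vinyl CH) should be cleaved, so the (1S,5S)-acetate should remain and is separated from the more polar diol; this sets the absolute configuration.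

Step 9
Reactants: 15 (1S,5S)-5-hydroxy-4-oxo-5-tridecanoylcyclopent-2-en-1-yl acetate
Product: 16 (1S,4R,5S)-4,5-dihydroxy-5-tridecanoylcyclopent-2-en-1-yl acetate
Conditions: NaBH4, CeCl3·7H2O, MeOH, −78 °C; AcOH quench
Reagents that add atoms: none
Why: Luche reduction should attack the conjugated ring carbonyl 1,2 in preference to the hindered side-chain ketone and from the face anti to the acyl and acetoxy groups (syn to the small tertiary OH), setting C-4 as (R) with its hydroxyl cis to the acetate and trans to the tertiary hydroxyl; the cold, non-basic work-up avoids 1,3-acetyl migration.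

Compound list
1 | (tert-butyldimethylsilyloxy)acetaldehyde | CC(C)(C)[Si](C)(C)OCC=O | starting material
2 | (Z)-1,2-bis[(tert-butyldimethylsilyl)oxy]ethene | CC(C)(C)[Si](C)(C)O/C=C\O[Si](C)(C)C(C)(C)C | intermediate
3 | tridecanoyl chloride | CCCCCCCCCCCCC(Cl)=O | starting material
4 | 2-[(tert-butyldimethylsilyl)oxy]-3-oxopentadecanal (racemic, largely enolised) | CCCCCCCCCCCCC(=O)C(O[Si](C)(C)C(C)(C)C)C=O | intermediate
5 | 2,3-dichloroprop-1-ene | ClCC(Cl)=C | starting material
6 | 1-bromo-3-chloro-2,2-dimethoxypropane | COC(CBr)(CCl)OC | intermediate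
7 | 3,3-dimethoxycycloprop-1-ene | COC1(OC)C=C1 | intermediate
8 | cycloprop-2-en-1-one (cyclopropenone) | O=C1C=C1 | intermediate
9 | chloromagnesium enolate of 4 (chelated; enolate oxygen cis to the acyl carbon) | Cl[Mg]O/C=C(O[Si](C)(C)C(C)(C)C)\C(=O)CCCCCCCCCCCC | intermediate
10 | chloromagnesium 1-{2-[(tert-butyldimethylsilyl)oxy]-1,3-dioxopentadecan-2-yl}cycloprop-2-en-1-olate (racemic) | CCCCCCCCCCCCC(=O)C(C=O)(O[Si](C)(C)C(C)(C)C)C1(O[Mg]Cl)C=C1 | intermediate
11 | chloro{(1Z)-4-[(tert-butyldimethylsilyl)oxy]-4-formyl-3,5-dioxoheptadec-1-en-1-yl}magnesium (racemic) | CCCCCCCCCCCCC(=O)C(C=O)(O[Si](C)(C)C(C)(C)C)C(=O)/C=C\[Mg]Cl | intermediate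
12 | chloromagnesium rac-(1S,5S)-5-[(tert-butyldimethylsilyl)oxy]-4-oxo-5-tridecanoylcyclopent-2-en-1-olate | CCCCCCCCCCCCC(=O)[C@]1(O[Si](C)(C)C(C)(C)C)C(=O)C=C[C@@H]1O[Mg]Cl | intermediate
13 | rac-(1S,5S)-5-[(tert-butyldimethylsilyl)oxy]-4-oxo-5-tridecanoylcyclopent-2-en-1-yl acetate | CCCCCCCCCCCCC(=O)[C@]1(O[Si](C)(C)C(C)(C)C)C(=O)C=C[C@@H]1OC(C)=O | intermediate
14 | rac-(1S,5S)-5-hydroxy-4-oxo-5-tridecanoylcyclopent-2-en-1-yl acetate (racemate, one enantiomer drawn) | CCCCCCCCCCCCC(=O)[C@]1(O)C(=O)C=C[C@@H]1OC(C)=O | intermediate
15 | (1S,5S)-5-hydroxy-4-oxo-5-tridecanoylcyclopent-2-en-1-yl acetate (single enantiomer) | CCCCCCCCCCCCC(=O)[C@]1(O)C(=O)C=C[C@@H]1OC(C)=O | intermediate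
16 | (1S,4R,5S)-4,5-dihydroxy-5-tridecanoylcyclopent-2-en-1-yl acetate | CCCCCCCCCCCCC(=O)[C@]1(O)[C@H](O)C=C[C@@H]1OC(C)=O | target

Total step count: 9. Longest linear sequence: 7 steps (steps 3–9).

Steps most likely to fail

Step 6. The enolate may attack through oxygen, cyclopropenone may take the nucleophile in conjugate fashion or oligomerise, or the vinylmagnesium intermediate may be quenched by proton or silyl transfer before it closes. In that case the two bonds are made one after the other by known reactions, setting out from 4. Commercial (Z)-3-iodoacrylic acid is converted with (COCl)2 and catalytic DMF into (Z)-3-iodoacryloyl chloride F1. Magnesium-mediated C-acylation of 4 (MgCl2, Et3N, MeCN, 0 °C) with F1 should give rac-2-[(tert-butyldimethylsilyl)oxy]-2-[(2Z)-3-iodoprop-2-enoyl]-3-oxopentadecanal F2. An intramolecular Nozaki–Hiyama–Kishi reaction (CrCl2, NiCl2 cat., DMF) should close the ring to rac-(4S,5S)-5-[(tert-butyldimethylsilyl)oxy]-4-hydroxy-5-tridecanoylcyclopent-2-en-1-one F3. Acetylation (Ac2O, DMAP) brings the route back at 13.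

Step 8. The lipase may discriminate the enantiomers poorly or turn over slowly, because the acetate sits next to a quaternary carbon. The resolution is then replaced by a desymmetrisation, setting out from 14. Luche reduction of the racemate should give racemic (1S,4R,5S)-4,5-dihydroxy-5-tridecanoylcyclopent-2-en-1-yl acetate F4. Acetylation of its secondary hydroxyl (Ac2O, pyridine) should give the meso compound (1R,2r,3S)-2-hydroxy-2-tridecanoylcyclopent-4-ene-1,3-diyl diacetate F5. Lipase-catalysed hydrolysis (Burkholderia cepacia lipase, pH 7 phosphate buffer/t-BuOMe) should remove the acetate on the (R)-carbinol carbon and come back to the route at 16.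

Step 9. The side-chain ketone may be reduced in competition, hydride may arrive from the wrong face, or the acetyl group may migrate under basic conditions. Substrate control is then replaced by reagent control: a Corey–Bakshi–Shibata reduction of 15 (oxazaborolidine catalyst, catecholborane, toluene, −78 °C), which prefers conjugated ketones and whose facial sense is set by the catalyst enantiomer (the matched one is used), leads from 15 directly to 16. This fallback makes no new compound (F0).

Further compounds
F1 | step 6 | (Z)-3-iodoacryloyl chloride | I/C=C\C(Cl)=O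
F2 | step 6 | rac-2-[(tert-butyldimethylsilyl)oxy]-2-[(2Z)-3-iodoprop-2-enoyl]-3-oxopentadecanal | CCCCCCCCCCCCC(=O)C(C=O)(O[Si](C)(C)C(C)(C)C)C(=O)/C=C\I
F3 | step 6 | rac-(4S,5S)-5-[(tert-butyldimethylsilyl)oxy]-4-hydroxy-5-tridecanoylcyclopent-2-en-1-one | CCCCCCCCCCCCC(=O)[C@]1(O[Si](C)(C)C(C)(C)C)C(=O)C=C[C@@H]1O
F4 | step 8 | racemic (1S,4R,5S)-4,5-dihydroxy-5-tridecanoylcyclopent-2-en-1-yl acetate (racemate, one enantiomer drawn) | CCCCCCCCCCCCC(=O)[C@]1(O)[C@H](O)C=C[C@@H]1OC(C)=O
F5 | step 8 | (1R,2r,3S)-2-hydroxy-2-tridecanoylcyclopent-4-ene-1,3-diyl diacetate (meso) | CCCCCCCCCCCCC(=O)[C@]1(O)[C@H](OC(C)=O)C=C[C@@H]1OC(C)=O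
F0 | step 9 | none | none
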